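| setting | Friday's | Wednesday's | Thursday's | gamma | theta |
|---|---|---|---|---|---|
| E | 2.9 M | 2.9 M | 2.9 M | 2.9 M | 2.9 M |
| L | 0.087 M | 0.087 M | 0.087 M | 0.0870 M | 0.0870 M |
| Z | 47 mM | 91 mM | 140 mM | 180 mM | 50 mM |
| remark | run made earlier | run made earlier | run made earlier |  |  |
| time |  |  |  | 12 min | 12 min |

| run | time / min | X / % | E / % |
|---|---|---|---|
| Friday's | 1.33 | 2.2 | 97.2 |
| Friday's | 2.50 | 6.3 | 93.5 |
| Friday's | 4.00 | 9.3 | 89.9 |
| Friday's | 5.00 | 10.3 | 88.4 |
| Friday's | 6.00 | 13.2 | 88.2 |
| Wednesday's | 0.500 | 3.7 | 96.0 |
| Wednesday's | 0.833 | 5.3 | 95.1 |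
| Wednesday's | 1.50 | 8.4 | 91.5 |
| Wednesday's | 3.00 | 13.7 | 86.3 |
| Wednesday's | 6.00 | 23.3 | 76.2 |
| Thursday's | 1.33 | 11.3 | 89.3 |
| Thursday's | 2.50 | 18.2 | 82.1 |
| Thursday's | 4.00 | 26.9 | 74.3 |
| Thursday's | 5.00 | 30.3 | 71.5 |
| Thursday's | 6.00 | 33.3 | 67.6 |

(scatter of a reading: 1 percentage point)

- the average divides the monomer in chains by the number of chains begun, living and dead together
- steps that have been proposed: D + L -> Q; Z -> G; E + Z -> D + X; E + D -> X + D
- the earlier runs do not show the number of chains; that part of a forecast is a guess

- which of the two ends with the longer chains by the average number of monomer units in a chain (chains begun, living or dead) ("neither" if they lie within 10%) (gamma / theta / neither)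
- average number of monomer units in a chain (chains begun, living or dead) at the end, gamma
- average number of monomer units in a chain (chains begun, living or dead) at the end, theta

**Thursday's slope.** In Thursday's run E falls from 89.3% at 1.33 min to 67.6% at 6.00 min, a logarithmic slope of 0.0596 min⁻¹ with 140 mM of Z charged. Friday's run, with 47 mM of Z, reads 0.0208 min⁻¹ between the same times, and Thursday's slope scaled by the charge of Z predicts 0.0200 min⁻¹. Within these readings the slope follows the Z charged; carrying it unchanged to the end, as a pseudo-first-order slope, is my assumption.

**One number.** For gamma, the scaled slope times 12 min gives u = 0.920, the depletion number, the logarithm of the factor by which E falls over the run at that constant slope. For theta, u = 0.255.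

**Mean E.** By E + D → X + D a living chain grows in proportion to E, so I replace the falling curve by its mean. As a share of the charge, that mean is the share of E lost divided by u: 0.654 in gamma, 0.882 in theta. Theta's chains should therefore be longer than gamma's, by a factor of 1.35, and I choose theta.

**Its limit.** u gives this ratio but no length, since the runs do not show the chains begun. One chain per Z charged gives 9.69 units in gamma and 13.1 in theta. Z may also go to G, so I read these as floors.

**The forecast.** It says theta, with 10 units for gamma and 13.5 for theta, as lengths rather than floors: “The number of chains remains inferred, so the upper ranges are wider.”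

    D + L → Q (k = 0.0200 L mol⁻¹ s⁻¹)
    Z → G (k = 0.0880 s⁻¹)
    E + Z → D + X (k = 0.0140 L mol⁻¹ s⁻¹)
    E + D → X + D, rate k4*[D]*[E] (k = 0.0330 L mol⁻¹ s⁻¹)

**The flask.** Theta ends longer (theta), with 36.8 units per chain against 29.4 in gamma, a ratio of 1.25 where u gave 1.35. Of the 180 mM of Z charged to gamma, 0.124 M stands as G at 12.0 min, while D and Q together hold 0.0562 M. A neighbour flask, like theta but with 0.20 M of Z, has u = 1.02 and a mean share of 0.626. Theta's length scaled by the mean shares gives 26.1 units for that neighbour, and it ends at 28.4.

The earlier runs and the new flask come from a simulation from invented constants, noise included.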